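The route rests on disconnecting the C4–C7 bond between the benzene ring and the hydroxymethyl carbon. In one operation, the phenoxide of 2,3,6-tribromophenol adds through its para carbon to formaldehyde, installing the CH2OH group and delivering the target without protecting groups. The step exploits the fact that C4 of the single aromatic ring, para to the oxygen-bearing C1, is the only oxygen-activated carbon left open: C2 and C6 (ortho) carry bromine, the C3 bromine is already in place meta to oxygen, and C5 is meta and unactivated. The precursor, a phenol with bromine at C2, C3 and C6 and hydrogen at C4 and C5, comes from 2,5-dibromophenol by one ortho-directed bromination.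

Key step: step 2

Assumption: formaldehyde 4 is used as its commercial 37% aqueous solution; ring atoms are numbered as in the phenol name (C1 bears the oxygen, C7 is the CH2OH carbon).

Step 1
Reactants: 1 2,5-dibromophenol; 2 N-bromosuccinimide
Product: 3 2,3,6-tribromophenol
Conditions: NBS (1.0 equiv, slow addition), iPr2NH (0.1 equiv), CH2Cl2, 0 °C to rt
Reagents that add atoms: N-bromosuccinimide, O=C1CCC(=O)N1Br
Why: Amine-mediated ortho-selective electrophilic bromination of a phenol, in which NBS and diisopropylamine form N-bromodiisopropylamine that hydrogen-bonds to the phenolic OH and hands bromine to the neighbouring carbon, so that C6, the only unsubstituted ortho carbon of 1, should be brominated in preference to the free para carbon.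

Step 2
Reactants: 3 2,3,6-tribromophenol; 4 formaldehyde
Product: 8 2,3,6-tribromo-4-(hydroxymethyl)phenol, via sodium 2,3,6-tribromophenoxide 5 (not isolated), via 2,3,6-tribromo-4-(hydroxymethyl)cyclohexa-2,5-dienone 6 (not isolated), via sodium 2,3,6-tribromo-4-(hydroxymethyl)phenoxide 7 (not isolated)
Conditions: NaOH (1.05 equiv), 37% aq. CH2O (5 equiv), H2O, 20 to 40 °C; then 1 M HCl, 0 °C, to pH 3
Reagents that add atoms: formaldehyde, C=O
Why: NaOH deprotonates 3 to phenoxide 5, an ambident nucleophile that attacks the carbonyl carbon of formaldehyde through its para carbon C4, creating the C4–C7 bond in dienone 6; loss of the C4 proton restores the aromatic ring as phenoxide 7, which cold dilute HCl protonates to 8. The closest known reaction type is the Lederer–Manasse hydroxymethylation of phenols with formaldehyde in aqueous alkali, which is established for phenols whose two ortho positions are blocked by alkyl or halogen groups. No ring is closed, and the only sp3 ring carbon that appears (C4 of 6, racemic) is flattened again on rearomatisation, so no stereocontrol is needed. The step needs para regioselectivity and a single addition, and both are secured by the substrate: C2 and C6 carry bromine, C5 is meta to the oxygen and unactivated, and after reaction no activated C–H remains. The competing pathway is ionisation of 7 to a quinone methide that a second phenoxide would capture as a diarylmethane; the three electron-withdrawing bromines disfavour it, and excess formaldehyde, mild temperature and only one equivalent of base (which also limits Cannizzaro loss of formaldehyde) should suppress it further.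

Compound list
1 | 2,5-dibromophenol | Oc1cc(Br)ccc1Br | starting material
2 | N-bromosuccinimide | O=C1CCC(=O)N1Br | starting material
3 | 2,3,6-tribromophenol | Oc1c(Br)ccc(Br)c1Br | intermediate
4 | formaldehyde (37% aqueous solution) | C=O | starting material
5 | sodium 2,3,6-tribromophenoxide | [Na+].[O-]c1c(Br)ccc(Br)c1Br | intermediate (not isolated)
6 | 2,3,6-tribromo-4-(hydroxymethyl)cyclohexa-2,5-dienone (racemic, transient) | O=C1C(Br)=CC(CO)C(Br)=C1Br | intermediate (not isolated)
7 | sodium 2,3,6-tribromo-4-(hydroxymethyl)phenoxide | [Na+].[O-]c1c(Br)cc(CO)c(Br)c1Br | intermediate (not isolated)
8 | 2,3,6-tribromo-4-(hydroxymethyl)phenol | OCc1cc(Br)c(O)c(Br)c1Br | target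

Total step count: 2
Longest linear sequence: 2 steps

Steps most likely to fail (the route has only two steps, so both are ranked)

1. Step 2. The tribrominated phenoxide is weakly nucleophilic and its para carbon is flanked by the C3 bromine, so C–C bond formation may stall. On long reaction times or during acidification the product may also condense onward through quinone methide formation. The fallback sets out from compound 3 and comes back to the route at compound 8. Duff formylation of 3 with hexamethylenetetramine in trifluoroacetic acid at reflux, followed by hydrolysis with aqueous HCl, should give 2,3,5-tribromo-4-hydroxybenzaldehyde F1. This brings the same carbon in at the aldehyde oxidation level through a stronger iminium electrophile, and an aldehyde cannot ionise to a quinone methide. Reduction of the formyl group with NaBH4 in MeOH/THF at 0 °C and a cold, mildly acidic quench should then return target 8.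

2. Step 1. Ortho direction may be lost, so that bromine enters at the free para carbon C4, or a second bromine may be introduced. The fallback sets out from compound 1 and comes back to the route at compound 3, and uses a removable para-blocking group. Sulfonation of 1 in concentrated H2SO4 at about 100 °C should place the bulky, reversibly bound sulfonic acid group at the less hindered para carbon, giving 2,5-dibromo-4-hydroxybenzenesulfonic acid F2. After dilution with water, one equivalent of Br2 at 0 to 10 °C can then only enter the remaining oxygen-activated carbon, giving 2,3,5-tribromo-4-hydroxybenzenesulfonic acid F3. Protodesulfonation in hot aqueous H2SO4 with steam (about 150 to 180 °C) should release 2,3,6-tribromophenol 3, which is expected to distil with the steam.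

Further compounds
F1 | step 2 | 2,3,5-tribromo-4-hydroxybenzaldehyde | O=Cc1cc(Br)c(O)c(Br)c1Br
F2 | step 1 | 2,5-dibromo-4-hydroxybenzenesulfonic acid | OS(=O)(=O)c1cc(Br)c(O)cc1Br
F3 | step 1 | 2,3,5-tribromo-4-hydroxybenzenesulfonic acid | OS(=O)(=O)c1cc(Br)c(O)c(Br)c1Br
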